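## Retrosynthetic overview

Feature: one ether oxygen joins C1 of ring A, wedged between the C2 methoxy group and the C6 bromine, to C2 of ring B beside the C1 hydroxyl. Ring B shows OH/OAr/Br/Br at C1/C2/C4/C6, and the four aryl C–Br bonds speak against any copper or palladium coupling.
Last disconnection: ring B is traced back to the saturated ring of a 2-aryloxycyclohexanone, so that bromine aromatizes it and places C4–Br and C6–Br in the same pot.
Ether disconnection: the O–C2 bond is cut at the sp3 alpha carbon, giving 4,6-dibromoguaiacol and 2-chlorocyclohexanone (from cyclohexanone) for a metal-free SN2.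
Ring A: 4,6-dibromoguaiacol goes back to guaiacol by bromination para and then ortho to the hydroxyl.
Ring order: no ring is constructed. Ring A is bought aromatic and completed first; ring B is bought as a carbocycle, attached through oxygen and aromatized last.

Key step: step 5

Remark: ring A is the methoxy ring (C1 = ether carbon, C2 = C–OMe), ring B the hydroxy ring (C1 = C–OH or C=O, C2 = ether carbon), and since the target is achiral all chiral intermediates are used as racemates.

## Route

Step 1
Reactants: 1 guaiacol (2-methoxyphenol); 2 bromine
Product: 3 4-bromo-2-methoxyphenol (4-bromoguaiacol)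
Conditions: Br2 (1.0 equiv), CH2Cl2, −10 → 0 °C
Reagents that add atoms: bromine (2), BrBr
Why: Electrophilic aromatic bromination in which the free hydroxyl, the strongest donor on the ring, steers one equivalent of bromine to its unhindered para carbon C4, while the low temperature and exact stoichiometry hold back a second substitution.

Step 2
Reactants: 3 4-bromo-2-methoxyphenol; 2 bromine
Product: 4 2,4-dibromo-6-methoxyphenol (4,6-dibromoguaiacol)
Conditions: tBuNH2 (2.0 equiv), Br2 (1.0 equiv), toluene, −30 °C; then 3 in CH2Cl2, −78 °C → rt
Reagents that add atoms: bromine (2), BrBr
Why: Amine-mediated ortho-bromination of a phenol, in which N-bromo-tert-butylamine formed in the flask associates with the phenolic OH in a non-polar medium and hands its bromine to the only free ortho carbon C6, overriding the pull of the methoxy group toward C5 that free bromine shows in polar solvents.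

Step 3
Reactants: 5 cyclohexanone
Product: 6 2-chlorocyclohexan-1-one (racemic)
Conditions: SO2Cl2 (1.0 equiv), CH2Cl2, 0 °C → rt
Reagents that add atoms: sulfuryl chloride, O=S(=O)(Cl)Cl
Why: Alpha-chlorination of a ketone through its enol, in which one equivalent of reagent and the slower enolization of the chloro ketone stop the reaction at the monochloride, whose new stereocenter forms racemic and is of no consequence.

Step 4
Reactants: 4 2,4-dibromo-6-methoxyphenol; 6 2-chlorocyclohexan-1-one
Product: 9 racemic 2-(2,4-dibromo-6-methoxyphenoxy)cyclohexan-1-one, via potassium phenoxide 7 (not isolated), via 2-iodocyclohexanone 8 (not isolated)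
Conditions: K2CO3 (1.5 equiv), KI (0.1 equiv), DMF, 60 °C
Reagents that add atoms: none
Why: Williamson ether synthesis with Finkelstein assistance, in which the soft, weakly basic phenoxide 7 displaces halide by SN2 at a secondary carbon activated by the neighbouring carbonyl (faster through iodide 8), which favours O-alkylation over Favorskii rearrangement or elimination, leaves both aryl C–Br bonds untouched because no transition metal is present, and gives the C2 stereocenter as a racemate that is erased in step 5.

Step 5
Reactants: 9 racemic 2-(2,4-dibromo-6-methoxyphenoxy)cyclohexan-1-one; 2 bromine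
Product: 14 2,4-dibromo-6-(2,4-dibromo-6-methoxyphenoxy)phenol (target CNP0236935.0), via 2,6-dibromo ketone 10 (not isolated), via cross-conjugated dienone 11 (not isolated), via 2-aryloxyphenol 12 (not isolated), via 4-bromo-2-aryloxyphenol 13 (not isolated)
Conditions: Br2 (2.0 equiv), HBr (cat.), dry AcOH/ClCH2CH2Cl, dark, 0 °C → rt; 80 °C, N2 sweep; then rt, Br2 (2.0 equiv)
Reagents that add atoms: bromine (2), BrBr
Why: Proposed new method: HBr-catalysed enolization should let the first two equivalents of bromine enter at the alpha carbons C2 and C6 of 9 to give 10, warming should drive out two molecules of HBr by 1,2-elimination (at C2–C3 helped by the aryloxy oxygen, which stabilizes the developing cation) to give dienone 11 with its CH2 at C4, and 11 should tautomerize at once to phenol 12, whose new C1 hydroxyl then guides the last two equivalents by electrophilic aromatic substitution to C4 (13) and C6 (14). The closest known reaction type is the alpha-bromination/dehydrobromination of cyclohexanones and cyclohexenones to phenols, which with surplus bromine carries on to ortho- and para-bromophenols (1-tetralone, for instance, ends as bromo-1-naphthols), whereas the full cascade on a ketone bearing an aryloxy group at C2 has not been shown. No ring is closed and no stereocenter is created, since the carbocycle bought as cyclohexanone merely becomes aromatic ring B, the carbonyl oxygen becomes the C1 hydroxyl, the alkyl aryl ether turns into the hindered diaryl ether, and the C2 stereocenter of 9 vanishes. The step needs bromine to act on ring B alone, which the substrate secures because an enolizable ketone and later a free phenol are far better nucleophiles than ring A, a diether already carrying two bromines whose remaining H3 and H5 each sit next to a bromine, and because the balanced equation uses up all four equivalents. Within ring B the hydroxyl outranks the electron-poor, twisted aryloxy group as a director, C4 and C6 are its only open para and ortho sites, and a ketone that happens to take up two bromines at C6 simply keeps one of them there on aromatization, so the pathways meet in 14. Dry solvent keeps the 2-bromo-2-aryloxy ketone eliminating instead of shedding ring A by hydrolysis, the nitrogen sweep removes HBr before it can cleave the methyl ether, and the acid-induced cyclodehydration to a tetrahydrodibenzofuran that other 2-aryloxycyclohexanones show is blocked because both ortho carbons of ring A are substituted.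

## Compound list

1 | guaiacol (2-methoxyphenol) | COc1ccccc1O | starting material
2 | bromine | BrBr | starting material
3 | 4-bromo-2-methoxyphenol (4-bromoguaiacol) | COc1cc(Br)ccc1O | intermediate
4 | 2,4-dibromo-6-methoxyphenol (4,6-dibromoguaiacol) | COc1cc(Br)cc(Br)c1O | intermediate
5 | cyclohexanone | O=C1CCCCC1 | starting material
6 | 2-chlorocyclohexan-1-one (racemic) | O=C1CCCCC1Cl | intermediate
7 | potassium 2,4-dibromo-6-methoxyphenoxide | COc1cc(Br)cc(Br)c1[O-].[K+] | intermediate
8 | 2-iodocyclohexan-1-one (racemic) | O=C1CCCCC1I | intermediate
9 | 2-(2,4-dibromo-6-methoxyphenoxy)cyclohexan-1-one (racemic) | COc1cc(Br)cc(Br)c1OC1CCCCC1=O | intermediate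
10 | 2,6-dibromo-2-(2,4-dibromo-6-methoxyphenoxy)cyclohexan-1-one (racemic mixture of diastereomers) | COc1cc(Br)cc(Br)c1OC1(Br)CCCC(Br)C1=O | intermediate
11 | 2-(2,4-dibromo-6-methoxyphenoxy)cyclohexa-2,5-dien-1-one | COc1cc(Br)cc(Br)c1OC1=CCC=CC1=O | intermediate
12 | 2-(2,4-dibromo-6-methoxyphenoxy)phenol | COc1cc(Br)cc(Br)c1Oc1ccccc1O | intermediate
13 | 4-bromo-2-(2,4-dibromo-6-methoxyphenoxy)phenol | COc1cc(Br)cc(Br)c1Oc1cc(Br)ccc1O | intermediate
14 | 2,4-dibromo-6-(2,4-dibromo-6-methoxyphenoxy)phenol (CNP0236935.0) | COc1cc(Br)cc(Br)c1Oc1cc(Br)cc(Br)c1O | target

## Step count and risks

Total step count: 5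
Longest linear sequence: 4 (steps 1, 2, 4, 5)

Steps most likely to fail:

1. **Step 5 (Proposed new method).**
   - Risk: after the first loss of HBr the ring holds an enol-ether double bond, and addition of bromine there could fix a bromine at C3 of ring B. Dehydrobromination without base may also stall at the bromo ketone stage, and acid may strip ring A from the alpha-bromo ether.
   - Fallback: known chemistry throughout, with ring B brought in already aromatic. It sets out from 4 and comes back to the route at 12.
   - Phenol 4 is deprotonated to 7 (K2CO3, DMAc, 150 °C) and displaces fluoride from bought 2-fluorobenzaldehyde by SNAr, which should give 2-(2,4-dibromo-6-methoxyphenoxy)benzaldehyde F1.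
   - Baeyer–Villiger oxidation with mCPBA (CH2Cl2, rt) should shift the oxygen-substituted aryl group onto oxygen and give 2-(2,4-dibromo-6-methoxyphenoxy)phenyl formate F2.
   - Methanolysis (catalytic K2CO3, MeOH, rt) frees phenol 12. Now isolated, 12 takes up two equivalents of bromine 2 (AcOH, rt) through 13 to 14, an ordinary ortho/para dibromination of a phenol.

2. **Step 4.**
   - Risk: sluggish substitution by a hindered, weakly nucleophilic phenoxide. This gives base-induced self-condensation, dehydrohalogenation or Favorskii-type ring contraction of the halo ketone time to compete.
   - Fallback: the electrophile is changed to one that cannot enolize. It sets out from 4 and comes back at 9.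
   - Phenoxide 7, generated from 4 with catalytic K2CO3 (DMF, 110 °C), opens bought cyclohexene oxide by anti SN2 attack to racemic trans-2-(2,4-dibromo-6-methoxyphenoxy)cyclohexan-1-ol F3.
   - Oxidation of the secondary alcohol with Dess–Martin periodinane (CH2Cl2, rt) should give ketone 9.

3. **Step 2.**
   - Risk: erosion of ortho selectivity, with bromine drifting to the carbon para to the methoxy group, or overbromination.
   - Fallback: the ortho carbon is marked with a carboxyl group that bromine later replaces. It sets out from 1 and comes back at 4.
   - Guaiacol 1 is converted with NaOH into dry sodium 2-methoxyphenoxide F4, which is carboxylated at its only free ortho carbon under Kolbe–Schmitt conditions (CO2 under pressure, 130 °C) to sodium 2-hydroxy-3-methoxybenzoate F5. Aqueous HCl then liberates 2-hydroxy-3-methoxybenzoic acid F6.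
   - One equivalent of bromine 2 (AcOH, rt) should enter para to the hydroxyl and give 5-bromo-2-hydroxy-3-methoxybenzoic acid F7.
   - A second equivalent in aqueous AcOH should attack the carboxyl-bearing carbon (ipso-bromodecarboxylation of a salicylic acid) and deliver 4. The carboxyl group meanwhile shields and deactivates the carbon para to the methoxy group.

## Further compounds

F1 | step 5 | 2-(2,4-dibromo-6-methoxyphenoxy)benzaldehyde | COc1cc(Br)cc(Br)c1Oc1ccccc1C=O
F2 | step 5 | 2-(2,4-dibromo-6-methoxyphenoxy)phenyl formate | COc1cc(Br)cc(Br)c1Oc1ccccc1OC=O
F3 | step 4 | trans-2-(2,4-dibromo-6-methoxyphenoxy)cyclohexan-1-ol (racemic, one enantiomer drawn) | COc1cc(Br)cc(Br)c1O[C@@H]1CCCC[C@H]1O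
F4 | step 2 | sodium 2-methoxyphenoxide | COc1ccccc1[O-].[Na+]
F5 | step 2 | sodium 2-hydroxy-3-methoxybenzoate | COc1cccc(C(=O)[O-])c1O.[Na+]
F6 | step 2 | 2-hydroxy-3-methoxybenzoic acid | COc1cccc(C(=O)O)c1O
F7 | step 2 | 5-bromo-2-hydroxy-3-methoxybenzoic acid | COc1cc(Br)cc(C(=O)O)c1O
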